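**Strategy.** Ring B is disconnected at C8–C8a and C4a–C5. Its C8 ketone lies between the quaternary carbinol C7 and the C8a=C4a alkene, so it maps onto a cyclobutanone (C8, C7, C6, C5) plus an alkyne (C8a≡C4a). The C7 oxygen and the C1 oxygen flank this unit, so one diisopropylsilylene can link them. Zerovalent nickel then inserts the tethered alkyne into the C8–C5 bond in one operation, closing ring B and a seven-membered siloxane ring without touching C6 or C7. The precursor is a (2S,3S)-2-methyl-2-silyloxy-3-alkylcyclobutanone, its side-chain ketone masked as a dioxolane, tethered to (E)-oct-6-ene-2,4-diyn-1-ol. Fluoride then frees the C1 oxygen for 6-endo closure of ring A.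

Key step: step 11

Numbering: the isochromene numbering of the target is used for every intermediate (C1 = OCH2, O2, C3 = propenyl-bearing carbon, C4, C4a, C5 = CH2, C6 = CH with the side chain, C7 = C(OH)CH3, C8 = C=O, C8a).

Remark: the tether alcohol is named by its eight-carbon chain, (E)-oct-6-ene-2,4-diyn-1-ol, since C1, C8a, C4a, C4, C3 and the three propenyl carbons all come from it; a seven-carbon chain cannot hold them.

Auxiliary: trans-2,5-dimethylpyrrolidine is used as a single enantiomer, chosen to deliver the 3S cyclobutanone (C6 of the target); both enantiomers of the amine are equally available for steps 4 and 5.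

**Step 1**
Reactants: 1 ethyl 3-oxodecanoate
Product: 2 ethyl 2-(2-heptyl-1,3-dioxolan-2-yl)acetate
Conditions: ethylene glycol, p-TsOH (cat.), toluene, reflux (Dean–Stark)
Reagents that add atoms: ethylene glycol, OCCO
Why: Acid-catalysed ketalisation with azeotropic removal of water should mask the ketone selectively, since the ester cannot form a dioxolane.

**Step 2**
Reactants: 2 ethyl 2-(2-heptyl-1,3-dioxolan-2-yl)acetate
Product: 3 2-(2-heptyl-1,3-dioxolan-2-yl)acetaldehyde
Conditions: iBu2AlH, CH2Cl2, −78 °C; aq. potassium sodium tartrate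
Reagents that add atoms: none
Why: Partial ester reduction by iBu2AlH at −78 °C should stop at the aldehyde because the aluminium hemiacetal, here chelated by a dioxolane oxygen, collapses only on work-up.

**Step 3**
Reactants: 3 2-(2-heptyl-1,3-dioxolan-2-yl)acetaldehyde
Product: 4 2-heptyl-2-(prop-2-en-1-yl)-1,3-dioxolane
Conditions: Ph3PCH3Br, KOtBu, THF, 0 °C → rt
Reagents that add atoms: methyltriphenylphosphonium bromide, C[P+](c1ccccc1)(c1ccccc1)c1ccccc1.[Br-]
Why: Wittig methylenation with the unstabilised ylide should give the terminal alkene (its CH2 becomes C5) without affecting the dioxolane.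

**Step 4**
Reactants: 5 propionyl chloride; 6 trans-2,5-dimethylpyrrolidine (one enantiomer)
Product: 7 1-(trans-2,5-dimethylpyrrolidin-1-yl)propan-1-one
Conditions: Et3N, CH2Cl2, 0 °C → rt
Reagents that add atoms: none
Why: N-Acylation of the secondary amine by the acid chloride with Et3N as acid scavenger should give the tertiary amide without touching the two pyrrolidine stereocentres.

**Step 5**
Reactants: 7 1-(trans-2,5-dimethylpyrrolidin-1-yl)propan-1-one; 4 2-heptyl-2-(prop-2-en-1-yl)-1,3-dioxolane
Product: 10 (3S)-3-[(2-heptyl-1,3-dioxolan-2-yl)methyl]-2-methylcyclobutan-1-one (mixture of C2 epimers), via keteniminium triflate 8 (not isolated), via cyclobutaniminium triflate 9 (not isolated)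
Conditions: Tf2O, 2,4,6-collidine, ClCH2CH2Cl, −20 °C; 4, reflux; then H2O, rt
Reagents that add atoms: water, O
Why: O-Triflation of the amide and loss of triflate under collidine should give the methylketeniminium ion, whose regioselective [2+2] cycloaddition with the 1-alkene (terminal CH2 to the iminium carbon, so the substituted carbon becomes C6 next to C7) and hydrolysis should give the cyclobutanone, the C2-symmetric auxiliary of the appropriate handedness shielding one face so that C6 is set as S, while the C7 epimer ratio is irrelevant because C7 becomes planar in step 6.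

**Step 6**
Reactants: 10 (3S)-3-[(2-heptyl-1,3-dioxolan-2-yl)methyl]-2-methylcyclobutan-1-one
Product: 11 {[(3S)-3-[(2-heptyl-1,3-dioxolan-2-yl)methyl]-2-methylcyclobut-1-en-1-yl]oxy}trimethylsilane
Conditions: TMSCl, Et3N, DMF, 80 °C
Reagents that add atoms: chlorotrimethylsilane, C[Si](C)(C)Cl
Why: Silyl enol ether formation under equilibrating conditions (amine hydrochloride, heat) should favour the more substituted C7=C8 isomer, the tetrasubstituted cyclobutene being the more stable one, and it removes the C7 epimer mixture.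

**Step 7**
Reactants: 11 {[(3S)-3-[(2-heptyl-1,3-dioxolan-2-yl)methyl]-2-methylcyclobut-1-en-1-yl]oxy}trimethylsilane
Product: 13 (2S,3S)-3-[(2-heptyl-1,3-dioxolan-2-yl)methyl]-2-hydroxy-2-methylcyclobutan-1-one, via silyloxy epoxide 12 (not isolated)
Conditions: DMDO, acetone/CH2Cl2, −78 → 0 °C; then AcOH, THF/H2O, rt
Reagents that add atoms: dimethyldioxirane, CC1(C)OO1
Why: Rubottom oxidation: dimethyldioxirane should epoxidise the electron-rich enol ether on the face away from the C6 side chain, and hydrolytic opening of the silyloxy epoxide then gives the tertiary C7 hydroxyl trans to that side chain (7S), with no peracid present to cause Baeyer–Villiger oxidation of the strained ketone.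

**Step 8**
Reactants: 14 (E)-crotonaldehyde
Product: 15 (3E)-1,1-dibromopenta-1,3-diene
Conditions: CBr4, PPh3, CH2Cl2, 0 °C
Reagents that add atoms: carbon tetrabromide, BrC(Br)(Br)Br
Why: The first stage of the Corey–Fuchs sequence (Wittig-type dibromo-olefination) should convert the enal into the dibromodiene with the E alkene unchanged.

**Step 9**
Reactants: 15 (3E)-1,1-dibromopenta-1,3-diene; 16 prop-2-yn-1-ol
Product: 18 (E)-oct-6-ene-2,4-diyn-1-ol, via bromoenynol 17 (not isolated)
Conditions: Pd2(dba)3 (cat.), tri(2-furyl)phosphine, Et3N, DMF, 80 °C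
Reagents that add atoms: none
Why: Palladium-catalysed coupling of a 1,1-dibromoalkene with a terminal alkyne (Sonogashira-type coupling at the bromine trans to the diene, then dehydrobromination of the bromoenyne) should give the unsymmetrical conjugated diyne directly with the E propenyl group preserved.

**Step 10**
Reactants: 13 (2S,3S)-3-[(2-heptyl-1,3-dioxolan-2-yl)methyl]-2-hydroxy-2-methylcyclobutan-1-one; 19 diisopropylsilyl bis(trifluoromethanesulfonate); 18 (E)-oct-6-ene-2,4-diyn-1-ol
Product: 21 (2S,3S)-2-{[diisopropyl((E)-oct-6-ene-2,4-diyn-1-yloxy)silyl]oxy}-3-[(2-heptyl-1,3-dioxolan-2-yl)methyl]-2-methylcyclobutan-1-one, via silyl triflate 20 (not isolated)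
Conditions: 19, 2,6-lutidine, CH2Cl2, −78 °C; then 18, −78 °C → rt
Reagents that add atoms: none
Why: Sequential O-silylation with a silylene bis-triflate should first turn the hindered tertiary alcohol into a monotriflate that cannot take up a second hindered alcohol and then capture the primary propargylic alcohol, giving the mixed bis-alkoxysilane under 2,6-lutidine, which leaves the dioxolane and the cyclobutanone intact.

**Step 11**
Reactants: 21 (2S,3S)-2-{[diisopropyl((E)-oct-6-ene-2,4-diyn-1-yloxy)silyl]oxy}-3-[(2-heptyl-1,3-dioxolan-2-yl)methyl]-2-methylcyclobutan-1-one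
Product: 22 (1S,9S)-9-[(2-heptyl-1,3-dioxolan-2-yl)methyl]-1-methyl-7-[(E)-pent-3-en-1-yn-1-yl]-3,3-di(propan-2-yl)-2,4-dioxa-3-silabicyclo[4.3.1]dec-6-en-10-one (ring B enone with the C7 oxygen and the C1 oxygen bridged by the silylene)
Conditions: Ni(cod)2 (10 mol%), PCy3 (20 mol%), toluene (0.01 M), 90 °C
Reagents that add atoms: none
Why: Proposed new method: zerovalent nickel should bind the C8 carbonyl and the tethered C8a≡C4a alkyne and couple them oxidatively to an oxanickelacyclopentene (new C8–C8a bond), after which β-carbon elimination opens the strained ring at C8–C5 and reductive elimination joins C5 to C4a. The closest known reaction is the intermolecular Ni(cod)2/phosphine-catalysed insertion of internal alkynes into cyclobutanones to give cyclohex-2-enones; the silicon-tethered intramolecular variant is the untested element. The seven-membered siloxane ring closes in the 7-exo-dig mode during the oxidative cyclisation, and ring B closes by ring expansion (formal [4+2]) in the reductive elimination. No stereocentre is formed, and C6 and C7 are spectators because only C8–C5 is broken, so their configuration is carried over from 21. Two selectivities are needed: the tether, reinforced by the preference of nickel for the alkyne carbon that bears the conjugating second alkyne, should place C8 on C8a, and nickel should take the primary carbon C5 and not the quaternary, oxygen-bearing C7 in the β-carbon elimination. The bridgehead position of C8a in 22 should be tolerable because the C8a=C4a bond is trans only within the nine-membered ring that contains the long Si–O bonds.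

**Step 12**
Reactants: 22 siloxane-bridged ring B enone
Product: 24 (6S,7S)-6-[(2-heptyl-1,3-dioxolan-2-yl)methyl]-7-hydroxy-7-methyl-3-[(E)-prop-1-en-1-yl]-6,7-dihydro-1H-isochromen-8(5H)-one, via enynone diol 23 (not isolated)
Conditions: TBAF, THF, 0 °C; then K2CO3 (cat.), MeOH, rt
Reagents that add atoms: none
Why: Fluoride should cleave both Si–O bonds, and the freed C1 alkoxide should add in a 6-endo-dig oxa-Michael (1,6-) fashion to C3 of the ynenone, the position activated through C4a=C8a by the C8 carbonyl, closing ring A as the conjugated pyran.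

**Step 13**
Reactants: 24 (6S,7S)-6-[(2-heptyl-1,3-dioxolan-2-yl)methyl]-7-hydroxy-7-methyl-3-[(E)-prop-1-en-1-yl]-6,7-dihydro-1H-isochromen-8(5H)-one
Product: 25 (6S,7S)-7-hydroxy-7-methyl-6-(2-oxononyl)-3-[(E)-prop-1-en-1-yl]-6,7-dihydro-1H-isochromen-8(5H)-one (CNP0324158.2)
Conditions: PPTS, acetone/H2O, 50 °C
Reagents that add atoms: water, O
Why: Mild acid-catalysed hydrolysis of the dioxolane should unmask the side-chain ketone, while the pyran dienol ether, deactivated towards protonation by conjugation with the C8 carbonyl, and the tertiary alcohol should persist.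

**Compound list**

1 | ethyl 3-oxodecanoate | CCCCCCCC(=O)CC(=O)OCC | starting material
2 | ethyl 2-(2-heptyl-1,3-dioxolan-2-yl)acetate | CCCCCCCC1(CC(=O)OCC)OCCO1 | intermediate
3 | 2-(2-heptyl-1,3-dioxolan-2-yl)acetaldehyde | CCCCCCCC1(CC=O)OCCO1 | intermediate
4 | 2-heptyl-2-(prop-2-en-1-yl)-1,3-dioxolane | CCCCCCCC1(CC=C)OCCO1 | intermediate
5 | propionyl chloride | CCC(Cl)=O | starting material
6 | trans-2,5-dimethylpyrrolidine (one enantiomer; auxiliary stereochemistry not shown in 6–9) | CC1CCC(C)N1 | starting material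
7 | 1-(trans-2,5-dimethylpyrrolidin-1-yl)propan-1-one | CCC(=O)N1C(C)CCC1C | intermediate
8 | trans-2,5-dimethyl-1-(prop-1-en-1-ylidene)pyrrolidin-1-ium trifluoromethanesulfonate (methylketeniminium salt, not isolated) | CC=C=[N+]1C(C)CCC1C.[O-]S(=O)(=O)C(F)(F)F | intermediate
9 | 1-{(3S)-3-[(2-heptyl-1,3-dioxolan-2-yl)methyl]-2-methylcyclobutylidene}-trans-2,5-dimethylpyrrolidin-1-ium trifluoromethanesulfonate (C2 epimers, not isolated) | C1(=[N+]2C(C)CCC2C)C(C)[C@H](CC3(CCCCCCC)OCCO3)C1.[O-]S(=O)(=O)C(F)(F)F | intermediate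
10 | (3S)-3-[(2-heptyl-1,3-dioxolan-2-yl)methyl]-2-methylcyclobutan-1-one (C2 epimers) | O=C1C(C)[C@H](CC2(CCCCCCC)OCCO2)C1 | intermediate
11 | {[(3S)-3-[(2-heptyl-1,3-dioxolan-2-yl)methyl]-2-methylcyclobut-1-en-1-yl]oxy}trimethylsilane | C[Si](C)(C)OC1=C(C)[C@H](CC2(CCCCCCC)OCCO2)C1 | intermediate
12 | 3-[(2-heptyl-1,3-dioxolan-2-yl)methyl]-4-methyl-1-(trimethylsilyloxy)-5-oxabicyclo[2.1.0]pentane, epoxide oxygen on the face opposite the C3 side chain (not isolated) | C[Si](C)(C)O[C@@]12C[C@@H](CC3(CCCCCCC)OCCO3)[C@]1(C)O2 | intermediate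
13 | (2S,3S)-3-[(2-heptyl-1,3-dioxolan-2-yl)methyl]-2-hydroxy-2-methylcyclobutan-1-one (hydroxyl trans to the side chain) | O=C1[C@@](C)(O)[C@H](CC2(CCCCCCC)OCCO2)C1 | intermediate
14 | (E)-crotonaldehyde | C/C=C/C=O | starting material
15 | (3E)-1,1-dibromopenta-1,3-diene | C/C=C/C=C(Br)Br | intermediate
16 | prop-2-yn-1-ol | C#CCO | starting material
17 | (4Z,6E)-4-bromoocta-4,6-dien-2-yn-1-ol (not isolated) | C/C=C/C=C(\Br)C#CCO | intermediate
18 | (E)-oct-6-ene-2,4-diyn-1-ol | C/C=C/C#CC#CCO | intermediate
19 | diisopropylsilyl bis(trifluoromethanesulfonate) | CC(C)[Si](OS(=O)(=O)C(F)(F)F)(OS(=O)(=O)C(F)(F)F)C(C)C | starting material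
20 | {[(1S,2S)-2-[(2-heptyl-1,3-dioxolan-2-yl)methyl]-1-methyl-4-oxocyclobutyl]oxy}di(propan-2-yl)silyl trifluoromethanesulfonate (not isolated) | O=C1[C@@](C)(O[Si](C(C)C)(C(C)C)OS(=O)(=O)C(F)(F)F)[C@H](CC2(CCCCCCC)OCCO2)C1 | intermediate
21 | (2S,3S)-2-{[diisopropyl((E)-oct-6-ene-2,4-diyn-1-yloxy)silyl]oxy}-3-[(2-heptyl-1,3-dioxolan-2-yl)methyl]-2-methylcyclobutan-1-one | O=C1[C@@](C)(O[Si](C(C)C)(C(C)C)OCC#CC#C/C=C/C)[C@H](CC2(CCCCCCC)OCCO2)C1 | intermediate
22 | (1S,9S)-9-[(2-heptyl-1,3-dioxolan-2-yl)methyl]-1-methyl-7-[(E)-pent-3-en-1-yn-1-yl]-3,3-di(propan-2-yl)-2,4-dioxa-3-silabicyclo[4.3.1]dec-6-en-10-one (cyclohexenone ring B; Si(iPr)2 links the C7 oxygen to the C8a–CH2–O oxygen; C4a carries the pentenynyl group) | C/C=C/C#CC1=C(CO[Si](C(C)C)(C(C)C)O2)C(=O)[C@]2(C)[C@H](CC3(CCCCCCC)OCCO3)C1 | intermediate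
23 | (5S,6S)-5-[(2-heptyl-1,3-dioxolan-2-yl)methyl]-6-hydroxy-2-(hydroxymethyl)-6-methyl-3-[(E)-pent-3-en-1-yn-1-yl]cyclohex-2-en-1-one (not isolated) | C/C=C/C#CC1=C(CO)C(=O)[C@@](C)(O)[C@H](CC2(CCCCCCC)OCCO2)C1 | intermediate
24 | (6S,7S)-6-[(2-heptyl-1,3-dioxolan-2-yl)methyl]-7-hydroxy-7-methyl-3-[(E)-prop-1-en-1-yl]-6,7-dihydro-1H-isochromen-8(5H)-one | C/C=C/C1=CC2=C(CO1)C(=O)[C@@](C)(O)[C@H](CC3(CCCCCCC)OCCO3)C2 | intermediate
25 | (6S,7S)-7-hydroxy-7-methyl-6-(2-oxononyl)-3-[(E)-prop-1-en-1-yl]-6,7-dihydro-1H-isochromen-8(5H)-one | C/C=C/C1=CC2=C(CO1)C(=O)[C@@](C)(O)[C@H](CC(=O)CCCCCCC)C2 | target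

**Step count and risks**

Total steps: 13. Longest linear sequence: 10 steps (steps 1, 2, 3, 5, 6, 7, 10, 11, 12, 13). Steps 4 and 8–9 are side branches.

Most likely to fail, in this order:

Step 11. Oxidative cyclisation within the tether may be outrun by nickel-mediated oligomerisation of the conjugated diyne, or be slowed by the strain of the bridged siloxane. The fallback gives up the tether and uses the established intermolecular nickel-catalysed insertion of an internal alkyne into a cyclobutanone. It sets out from 13 and 18. Alcohol 13 is capped with TESOTf and 2,6-lutidine as (2S,3S)-3-[(2-heptyl-1,3-dioxolan-2-yl)methyl]-2-methyl-2-(triethylsilyloxy)cyclobutan-1-one F1. Alcohol 18 is capped with TBSCl and imidazole as tert-butyl(dimethyl)[(E)-oct-6-ene-2,4-diyn-1-yloxy]silane F2. The two are heated with Ni(cod)2 and PCy3 in toluene at 100 °C; the conjugating second alkyne should direct nickel to C4a, so that C8 bonds to C8a. This should give (5S,6S)-2-{[tert-butyl(dimethyl)silyl]oxymethyl}-5-[(2-heptyl-1,3-dioxolan-2-yl)methyl]-6-methyl-3-[(E)-pent-3-en-1-yn-1-yl]-6-(triethylsilyloxy)cyclohex-2-en-1-one F3. TBAF then removes both silyl groups to give diol 23, which cyclises under the conditions of step 12, and the route is rejoined at 24.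

Step 5. Facial discrimination by the auxiliary may be insufficient with an unbranched 1-alkene, or the dioxolane may be opened by the electrophilic triflate species. The fallback sets the C6 configuration by desymmetrisation and sets out from 4. Dichloroketene (Cl3CCOCl, activated Zn, Et2O) should add to 4 to give racemic 2,2-dichloro-3-[(2-heptyl-1,3-dioxolan-2-yl)methyl]cyclobutan-1-one F4. Reductive dechlorination (Zn, NH4Cl, MeOH) gives the achiral 3-[(2-heptyl-1,3-dioxolan-2-yl)methyl]cyclobutan-1-one F5. Enantiotopic deprotonation with lithium bis[(S)-1-phenylethyl]amide (or its antipode, chosen to give the 3S product) in the presence of TESCl gives triethyl{[(3S)-3-[(2-heptyl-1,3-dioxolan-2-yl)methyl]cyclobut-1-en-1-yl]oxy}silane F6. MeLi then regenerates the lithium enolate, and MeI methylates it at C7, returning to the route at 10.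

Step 6. Equilibration may not favour the C7=C8 enol ether strongly enough, so that the oxidation of step 7 would be diverted to C5. The fallback generates the C7 enolate regiospecifically and sets out from 10. Sulfuryl chloride in CH2Cl2 at 0 °C chlorinates through the more substituted enol and should give (3S)-2-chloro-3-[(2-heptyl-1,3-dioxolan-2-yl)methyl]-2-methylcyclobutan-1-one F7. Zinc dust with TMSCl in Et2O then reduces the C–Cl bond to the zinc enolate, which is silylated on oxygen, returning to the route at 11.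

**Further compounds**

F1 | step 11 | (2S,3S)-3-[(2-heptyl-1,3-dioxolan-2-yl)methyl]-2-methyl-2-(triethylsilyloxy)cyclobutan-1-one | O=C1[C@@](C)(O[Si](CC)(CC)CC)[C@H](CC2(CCCCCCC)OCCO2)C1
F2 | step 11 | tert-butyl(dimethyl)[(E)-oct-6-ene-2,4-diyn-1-yloxy]silane | C/C=C/C#CC#CCO[Si](C)(C)C(C)(C)C
F3 | step 11 | (5S,6S)-2-{[tert-butyl(dimethyl)silyl]oxymethyl}-5-[(2-heptyl-1,3-dioxolan-2-yl)methyl]-6-methyl-3-[(E)-pent-3-en-1-yn-1-yl]-6-(triethylsilyloxy)cyclohex-2-en-1-one | C/C=C/C#CC1=C(CO[Si](C)(C)C(C)(C)C)C(=O)[C@@](C)(O[Si](CC)(CC)CC)[C@H](CC2(CCCCCCC)OCCO2)C1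
F4 | step 5 | 2,2-dichloro-3-[(2-heptyl-1,3-dioxolan-2-yl)methyl]cyclobutan-1-one (racemic) | O=C1CC(CC2(CCCCCCC)OCCO2)C1(Cl)Cl
F5 | step 5 | 3-[(2-heptyl-1,3-dioxolan-2-yl)methyl]cyclobutan-1-one | O=C1CC(CC2(CCCCCCC)OCCO2)C1
F6 | step 5 | triethyl{[(3S)-3-[(2-heptyl-1,3-dioxolan-2-yl)methyl]cyclobut-1-en-1-yl]oxy}silane | CC[Si](CC)(CC)OC1=C[C@H](CC2(CCCCCCC)OCCO2)C1
F7 | step 6 | (3S)-2-chloro-3-[(2-heptyl-1,3-dioxolan-2-yl)methyl]-2-methylcyclobutan-1-one (C2 epimers) | O=C1C(C)(Cl)[C@H](CC2(CCCCCCC)OCCO2)C1
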